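common to all: starting material 0.050 M; initiator 1.4 mM
- maple: reagent 0.10 M; scavenger 0.017 M; run made earlier
- ash: reagent 0.10 M; scavenger 0.052 M; run made earlier
- alpha: reagent 0.100 M; scavenger 0.0220 M; time 15 h
- theta: reagent 0.100 M; scavenger 0.0340 M; time 15 h
- beta: reagent 0.100 M; scavenger 0.0150 M; time 15 h

| run | time / h | starting material / % | product / % |
|---|---|---|---|
| maple | 2.00 | 95.5 | 4.0 |
| maple | 4.00 | 91.3 | 9.0 |
| maple | 6.00 | 86.8 | 12.7 |
| maple | 8.00 | 83.4 | 16.4 |
| ash | 1.00 | 98.0 | 1.9 |
| ash | 2.50 | 95.0 | 5.8 |
| ash | 5.00 | 90.1 | 9.9 |
| ash | 8.00 | 83.7 | 15.7 |

(scatter of a reading: 0.5 percentage points)

* part of the starting material that has reacted at the end, alpha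
* part of the starting material that has reacted at the end, theta
* part of the starting material that has reacted at the end, beta
* what raising the concentration of scavenger from its lowest to its highest value here does to the part of the starting material that has reacted (changes below 5 percentage points count as none) (it falls / it rises / no change)

- the analysis behind the earlier runs scatters by 0.5 percentage points, standard deviation

**The runs.** Maple and ash differ in c(scavenger) by a factor of 3.06, yet at 8.00 h they hold 83.4% and 83.7% of the starting material, a gap of 0.3 percentage points against a scatter of 0.5 points. So this reckoning gives alpha, theta and beta one curve and expects no change, though beta's 0.0150 M stands a little below maple's charge.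

**The constant.** The mean loss at that hour is 16.4%. Minus the logarithm of the fraction left, divided by the time, gives k_app = 0.0225 /h, the apparent first-order constant. Carried to 15 h, it gives 28.6%, the figure this reckoning commits to.

**The bracket.** From above, a straight line at the mean rate gives 30.8%. From below, suppose the rate follows c(starting material)·c(reagent), with reagent lost one for one. The ratio of the two remaining fractions then grows exponentially, reaching 1.19 at 15 h, which means 27.8% reacted. The scatter of the mean, stretched to that hour, adds 0.66 points on either side.

**The result.** The forecast, inside the bracket, gives 29.5%, 29.5% and 29.5% with no change, holding that “the rate does not depend on scavenger over this range”. The simulation gives 27.4% for alpha, 27.5% for theta and 27.4% for beta, so the trend is no change, with a change of 0.015 points; scavenger is not the reason for the level reached. Theta stands 0.30 points under the lower bound, against the allowance of 0.66 points.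

    initiator → 2 initiating radical (k = 1.30 × 10⁻⁴ /min)
    reagent + first chain carrier ⇌ product + second chain carrier (K = 2.30, k = 5900 /M/min)
    starting material + second chain carrier → released group + first chain carrier (k = 8600 /M/min)
    scavenger + released group → scavenged by-product (k = 0.130 /M/min)
    2 first chain carrier → ended chains (k = 3.00 × 10⁶ /M/s)
    starting material + initiating radical → capped initiator + first chain carrier (k = 4.60 × 10⁵ /M/min)
    reagent + released group ⇌ idle adduct, settled at all times (K = 1100 /M)

**Chain ending.** Theta's result gives k_app = 0.0214 /h, against the 0.0225 /h carried over. Theta stands at 27.5% at 15 h because pairs of first chain carrier end each other (termination) and the reading comes early: without that step it reaches 100%, and at ten times the time it reaches 89.6%. For a neighbour flask, theta with 3.5 × 10⁻⁴ M of initiator and all else held, k_app scaled by the square root of the initiator ratio gives 15.5%, and that flask gives 14.9%.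

The data are simulated on assumed constants; the scatter is artificial.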